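**Plan**
Retrosynthetic cuts, in order: the C6–O acyl bond (ester); C5–C6, which opens the ten-membered carbocycle; O–C3 and C1–C2 of the furanone; C11=C13; C7–C8 and O8–C12 of the lactone.
Enabling feature: C6 is a secondary allylic carbinol. It lies between the Z-trisubstituted C4(Me)=C5 alkene on C3 of the 3(2H)-furanone ring (O, C10, C1, C2, C3) and C7 of the trans γ-lactone ring (C7, C8, O, C12, C11). The C1–C10 ring can therefore be closed by adding a Z-alkenyl metal at C5 to a formyl group at C6.
Forward order of rings: γ-lactone (aldol–lactonisation on a C8 aldehyde), exocyclic methylene, furanone (aldol at C1–C2, oxidation, cyclodehydration), ten-membered ring (C5–C6), then the side-chain ester.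
Stereochemistry: C10 comes from (R)-citramalic acid. C7 and C8 come from an oxazolidinone-controlled syn aldol that lactonises to the trans lactone. The Z-iodoalkene comes from a chelated anti-carbomagnesiation, C6 from control by C7 in the ring closure, and C2' from (R)-2-methylglycidol.

Key step: step 19

Remark: atom labels follow germacrane numbering. C1 is the furanone ketone, C2/C3 its enol-ether alkene, and C4/C5 the side alkene with methyl C15 on C4. C6 is the ester carbinol, C7/C8 the lactone ring carbons (O on C8), C9 the methylene, and C10 the quaternary carbon with methyl C14. C11/C12/C13 are the α-carbon, carbonyl and exocyclic methylene of the lactone. Compounds 22 and 24 are racemic and 27 is a pair of C1 epimers, because those carbinol centres are oxidised away. (R)-Citramalic acid and (R)-2-methylglycidol are taken as commercial.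

Step 1
Reactants: 1 (R)-citramalic acid
Product: 2 (2R)-2-methylbutane-1,2,4-triol
Conditions: BH3·SMe2, B(OMe)3, THF, 0 °C → rt; MeOH
Reagents that add atoms: none
Why: Borane reduction of carboxylic acids takes both CO2H groups to CH2OH and cannot touch the quaternary carbinol, so C10 keeps the R configuration of the chiral pool.

Step 2
Reactants: 2 (2R)-2-methylbutane-1,2,4-triol
Product: 3 2-[(4R)-2,2,4-trimethyl-1,3-dioxolan-4-yl]ethan-1-ol
Conditions: Me2C(OMe)2, TsOH (cat.), acetone, rt
Reagents that add atoms: 2,2-dimethoxypropane, COC(C)(C)OC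
Why: Acid-catalysed transketalisation under thermodynamic control favours the five-membered 1,2-acetonide over the 1,3-dioxane with its syn-axial methyl groups, which leaves only the future C8 hydroxyl free.

Step 3
Reactants: 3 acetonide alcohol
Product: 4 2-[(4R)-2,2,4-trimethyl-1,3-dioxolan-4-yl]acetaldehyde (C8 aldehyde)
Conditions: TEMPO (cat.), PhI(OAc)2, CH2Cl2, rt
Reagents that add atoms: none
Why: The oxoammonium (TEMPO) oxidation stops at the aldehyde under near-neutral conditions that spare the acetonide and do not provoke β-elimination of the C10 oxygen.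

Step 4
Reactants: 5 (4R)-4-benzyl-1,3-oxazolidin-2-one; 6 methyl 4-chloro-4-oxobutanoate
Product: 7 methyl 4-[(4R)-4-benzyl-2-oxo-1,3-oxazolidin-3-yl]-4-oxobutanoate
Conditions: Et3N, DMAP (cat.), CH2Cl2, 0 °C → rt
Reagents that add atoms: none
Why: DMAP-catalysed N-acylation places the auxiliary on the carboxyl carbon that becomes C6, while the methyl ester marks C12.

Step 5
Reactants: 7 succinyl imide; 4 C8 aldehyde
Product: 10 trans-lactone imide (7R,8S,10R), via boron enolate 8 (not isolated), via syn aldol adduct 9 (not isolated)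
Conditions: Bu2BOTf, Et3N, CH2Cl2, −78 → 0 °C; 4, −78 → 0 °C; pH 7 buffer, H2O2, MeOH, 0 °C; PPTS (cat.), PhMe, 50 °C
Reagents that add atoms: dibutylboron triflate, CCCCB(CCCC)OS(=O)(=O)C(F)(F)F (boron unit present only in 8)
Why: Soft enolisation occurs only at the imide, and the Evans syn aldol reaction of Z-enolate 8 through a Zimmerman–Traxler chair, with the benzyl group shielding one face, sets 7R and 8S under reagent control; lactonisation of O8 onto the C12 ester then turns the syn aldol into the trans-4,5-disubstituted γ-lactone.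

Step 6
Reactants: 10 trans-lactone imide
Product: 12 lactone acid (7R,8S,10R), via peroxy acid 11 (not isolated)
Conditions: LiOH, H2O2, THF–H2O, 0 °C; Na2SO3; 1 M HCl to pH 3, 0 °C
Reagents that add atoms: hydrogen peroxide, OO
Why: Hydroperoxide attacks the exocyclic imide carbonyl selectively (standard auxiliary cleavage), sulfite reduces 11, and any lactone opened by hydroxide recloses on acidification because O8 is the only hydroxyl present.

Step 7
Reactants: 12 lactone acid
Product: 13 (4S,5S)-4-(hydroxymethyl) lactone (7S,8S,10R)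
Conditions: BH3·SMe2, THF, 0 °C → rt; MeOH
Reagents that add atoms: none
Why: Borane reduces a free carboxylic acid much faster than a γ-lactone, and the non-basic medium avoids the alkoxide that could shift the lactone from O8 to O6.

Step 8
Reactants: 13 hydroxymethyl lactone
Product: 14 C6 tert-butyldiphenylsilyl ether
Conditions: TBDPSCl, imidazole, CH2Cl2, rt
Reagents that add atoms: tert-butyl(chloro)diphenylsilane, CC(C)(C)[Si](Cl)(c1ccccc1)c1ccccc1
Why: Routine silylation of the primary alcohol gives an ether that withstands LDA and the aqueous acid needed later for the acetonide.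

Step 9
Reactants: 14 silyl ether lactone
Product: 18 α-methylene lactone acetonide (7S,8S,10R), via lithium enolate 15 (not isolated), via Mannich base 16 (not isolated), via methiodide 17 (not isolated)
Conditions: LDA, THF, −78 °C; CH2=NMe2+ I−, −78 °C → rt; MeI, MeOH, rt; aq. NaHCO3, CH2Cl2, rt
Reagents that add atoms: Eschenmoser's salt, C=[N+](C)C.[I-]; lithium diisopropylamide, CC(C)N([Li])C(C)C (lithium only in 15); iodomethane, CI (carbon only in 17)
Why: In this Mannich-type α-methylenation the enolate is aminomethylated anti to the C7 substituent, and quaternisation followed by mild E1cB loss of trimethylamine can only give the exocyclic C11=C13 alkene because the leaving group sits on C13.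

Step 10
Reactants: 18 α-methylene lactone acetonide
Product: 19 C1,C10-diol
Conditions: AcOH–H2O (4:1), 40 °C
Reagents that add atoms: none
Why: Aqueous acetic acid hydrolyses the acetonide, while the TBDPS ether, the lactone and the acrylate unit are inert to it.

Step 11
Reactants: 19 diol
Product: 20 α-hydroxy aldehyde (C1 formyl with free C10 hydroxyl)
Conditions: IBX, DMSO, rt
Reagents that add atoms: none
Why: IBX oxidises the primary alcohol of a 1,2-diol without glycol cleavage, and the tertiary C10 carbinol cannot be oxidised.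

Step 12
Reactants: 20 α-hydroxy aldehyde
Product: 21 C10 triethylsilyl ether aldehyde
Conditions: TESOTf, 2,6-lutidine, CH2Cl2, −78 → 0 °C
Reagents that add atoms: triethylsilyl triflate, CC[Si](CC)(CC)OS(=O)(=O)C(F)(F)F
Why: The silyl triflate with a hindered pyridine base caps the tertiary alcohol, and the aldehyde has no α-hydrogen, so neither enol silane formation nor epimerisation can occur.

Step 13
Reactants: 22 but-3-yn-2-ol (racemic)
Product: 24 (Z)-4-iodo-3-methylbut-3-en-2-ol (racemic), via oxamagnesacycle 23 (not isolated)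
Conditions: MeMgBr (3 equiv), CuI (cat.), THF–Et2O, −20 °C → rt; I2, −78 → 0 °C; aq. NH4Cl
Reagents that add atoms: methylmagnesium bromide, C[Mg]Br; iodine, II
Why: Copper-catalysed anti-carbomagnesiation of the propargylic alkoxide delivers methyl to the internal alkyne carbon and gives the chelated five-membered alkenylmagnesium alkoxide 23, so iodinolysis with retention places iodine cis to the carbinol carbon (Z).

Step 14
Reactants: 24 (Z)-iodo allylic alcohol
Product: 25 (Z)-4-iodo-3-methylbut-3-en-2-one
Conditions: Dess–Martin periodinane, CH2Cl2, 0 °C → rt, dark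
Reagents that add atoms: none
Why: Dess–Martin oxidation of the allylic alcohol is fast and mild enough to preserve the Z geometry of the iodoalkene.

Step 15
Reactants: 25 (Z)-iodo enone; 21 C1 aldehyde
Product: 27 β-hydroxy ketone (C1 epimers; 4Z,7S,8S,10R), via boron dienolate 26 (not isolated)
Conditions: 25, Bu2BOTf, iPr2NEt, Et2O, −78 °C; 21, −78 → −20 °C; pH 7 buffer
Reagents that add atoms: dibutylboron triflate, CCCCB(CCCC)OS(=O)(=O)C(F)(F)F (boron unit present only in 26)
Why: In this boron-mediated methyl ketone aldol reaction enolisation is possible only at the methyl group, and the cross-conjugated dienolate adds to the aldehyde rather than to the lactone or the acrylate, so the C1–C2 bond forms chemoselectively.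

Step 16
Reactants: 27 β-hydroxy ketone
Product: 28 1,3-diketone (C1 and C3 carbonyls)
Conditions: Dess–Martin periodinane, CH2Cl2, 0 °C → rt, dark
Reagents that add atoms: none
Why: Dess–Martin periodinane converts β-hydroxy ketones into 1,3-diketones without affecting silyl ethers, the iodoalkene or the α-methylene lactone.

Step 17
Reactants: 28 1,3-diketone
Product: 31 furanone alcohol (4Z,7S,8S,10R), via C10-hydroxy diketone 29 (not isolated), via silylated furanone 30 (not isolated)
Conditions: HF·pyridine, THF, 0 °C → rt, dark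
Reagents that add atoms: none
Why: Desilylation frees the C10 hydroxyl, which adds 5-exo-trig to the C3 carbonyl and loses water (the classical acid-catalysed cyclodehydration of an α'-hydroxy 1,3-diketone to a 3(2H)-furanone) faster than the enol can attack C5, and longer exposure cleaves the primary TBDPS ether.

Step 18
Reactants: 31 furanone alcohol
Product: 32 formyl lactone with Z-alkenyl iodide (4Z,7R,8S,10R)
Conditions: Dess–Martin periodinane, NaHCO3, CH2Cl2, 0 °C; filtration only, used at once
Reagents that add atoms: none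
Why: Buffered Dess–Martin oxidation is neutral and fast, which matters because C7–H of 32 is both α to the formyl group and allylic, so no base or chromatography is allowed to reach it.

Step 19
Reactants: 32 formyl lactone with Z-alkenyl iodide
Product: 34 macrocyclic C6 alcohol (4Z,6R,7S,8S,10R), via alkenylchromium(III) species 33 (not isolated)
Conditions: CrCl2 (15 equiv), NiCl2 (1 mol% of Cr), degassed DMF–THF, 2 mM, slow addition of 32, rt; H2O
Reagents that add atoms: chromium(II) chloride, Cl[Cr]Cl (chromium only in 33)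
Why: Ni(0), formed from NiCl2 by Cr(II), inserts into the C5–I bond with retention, transmetalation gives the Z-alkenylchromium(III) species 33, and this adds 1,2 to the C6 formyl group before the chromium alkoxide is hydrolysed (Nozaki–Hiyama–Kishi reaction). The closest known reaction type is the Ni/Cr-mediated alkenyl iodide–aldehyde macrocyclisation used for medium rings and furan-bridged carbocycles. The ten-membered carbocycle C1–C10 (nine atoms when counted through the C3–O–C10 bridge) closes in exo-trig mode with the carbonyl oxygen ending outside the ring, and the planar furanone, the Z-alkene and the trans lactone act as rigid turns that bring C5 and C6 together. The new C6 stereocentre is controlled by C7: in the Felkin–Anh rotamer the C7–C8 bond, which also carries the tether, lies anti to the incoming C5 and C7–H flanks the trajectory, so C5 should reach the Re face and give the 6R alcohol. The step needs chemoselectivity for the aldehyde over the furanone ketone, the lactone and the acrylate, which the low basicity and strong aldehyde preference of organochromium(III) reagents secure, and the same non-basic medium should leave C7–H untouched. High dilution with slow addition favours ring closure over dimerisation.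

Step 20
Reactants: 35 (R)-2-methylglycidol
Product: 36 (S)-2-methyloxirane-2-carboxylic acid
Conditions: RuCl3 (cat.), NaIO4, MeCN–EtOAc–H2O, 0 °C → rt
Reagents that add atoms: sodium periodate, [Na+].[O-]I(=O)(=O)=O (net source of the second carboxyl oxygen)
Why: Catalytic ruthenium tetroxide oxidises 2,3-epoxy alcohols to glycidic acids without opening the epoxide, and the quaternary centre cannot epimerise (R becomes S only through the priority rules).

Step 21
Reactants: 34 macrocyclic C6 alcohol; 36 (S)-epoxy acid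
Product: 38 target CNP0321429.1, via mixed anhydride 37 (not isolated)
Conditions: 36, 2,4,6-Cl3C6H2COCl, Et3N, PhMe, rt; 34, DMAP, rt
Reagents that add atoms: 2,4,6-trichlorobenzoyl chloride, O=C(Cl)c1c(Cl)cc(Cl)cc1Cl (aroyl unit only in 37)
Why: In the Yamaguchi esterification DMAP attacks the less hindered glycidoyl carbonyl of 37, and the acylpyridinium acylates O6 with retention at C6 and C2', which should be faster than migration of the lactone from O8 to O6 in this aprotic, weakly basic medium.

**Compound list**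
1 | (R)-citramalic acid [(2R)-2-hydroxy-2-methylbutanedioic acid] | C[C@@](O)(CC(=O)O)C(=O)O | starting material
2 | (2R)-2-methylbutane-1,2,4-triol | C[C@@](O)(CCO)CO | intermediate
3 | 2-[(4R)-2,2,4-trimethyl-1,3-dioxolan-4-yl]ethan-1-ol | C[C@@]1(CCO)COC(C)(C)O1 | intermediate
4 | 2-[(4R)-2,2,4-trimethyl-1,3-dioxolan-4-yl]acetaldehyde | C[C@@]1(CC=O)COC(C)(C)O1 | intermediate
5 | (4R)-4-benzyl-1,3-oxazolidin-2-one | O=C1N[C@H](Cc2ccccc2)CO1 | starting material
6 | methyl 4-chloro-4-oxobutanoate | COC(=O)CCC(=O)Cl | starting material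
7 | methyl 4-[(4R)-4-benzyl-2-oxo-1,3-oxazolidin-3-yl]-4-oxobutanoate | COC(=O)CCC(=O)N1C(=O)OC[C@H]1Cc1ccccc1 | intermediate
8 | (Z)-O-dibutylboryl enolate of imide 7 | COC(=O)C/C=C(\OB(CCCC)CCCC)N1C(=O)OC[C@H]1Cc1ccccc1 | intermediate
9 | methyl (3R,4S)-3-[(4R)-4-benzyl-2-oxo-1,3-oxazolidine-3-carbonyl]-4-hydroxy-5-[(4R)-2,2,4-trimethyl-1,3-dioxolan-4-yl]pentanoate (syn aldol) | O=C(N1C(=O)OC[C@H]1Cc1ccccc1)[C@H](CC(=O)OC)[C@@H](O)C[C@]1(C)COC(C)(C)O1 | intermediate
10 | (4R)-4-benzyl-3-[(2S,3R)-5-oxo-2-{[(4R)-2,2,4-trimethyl-1,3-dioxolan-4-yl]methyl}oxolane-3-carbonyl]-1,3-oxazolidin-2-one (trans lactone) | O=C1C[C@@H](C(=O)N2C(=O)OC[C@H]2Cc2ccccc2)[C@H](C[C@]2(C)COC(C)(C)O2)O1 | intermediate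
11 | (2S,3R)-5-oxo-2-{[(4R)-2,2,4-trimethyl-1,3-dioxolan-4-yl]methyl}oxolane-3-carboperoxoic acid | O=C1C[C@@H](C(=O)OO)[C@H](C[C@]2(C)COC(C)(C)O2)O1 | intermediate
12 | (2S,3R)-5-oxo-2-{[(4R)-2,2,4-trimethyl-1,3-dioxolan-4-yl]methyl}oxolane-3-carboxylic acid | O=C1C[C@@H](C(=O)O)[C@H](C[C@]2(C)COC(C)(C)O2)O1 | intermediate
13 | (4S,5S)-4-(hydroxymethyl)-5-{[(4R)-2,2,4-trimethyl-1,3-dioxolan-4-yl]methyl}oxolan-2-one | O=C1C[C@@H](CO)[C@H](C[C@]2(C)COC(C)(C)O2)O1 | intermediate
14 | (4S,5S)-4-{[tert-butyl(diphenyl)silyl]oxymethyl}-5-{[(4R)-2,2,4-trimethyl-1,3-dioxolan-4-yl]methyl}oxolan-2-one | O=C1C[C@@H](CO[Si](c2ccccc2)(c2ccccc2)C(C)(C)C)[C@H](C[C@]2(C)COC(C)(C)O2)O1 | intermediate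
15 | lithium enolate of lactone 14 | [Li]OC1=C[C@@H](CO[Si](c2ccccc2)(c2ccccc2)C(C)(C)C)[C@H](C[C@]2(C)COC(C)(C)O2)O1 | intermediate
16 | (3S,4S,5S)-3-[(dimethylamino)methyl] derivative of 14 (C13 trans to C6) | O=C1[C@H](CN(C)C)[C@@H](CO[Si](c2ccccc2)(c2ccccc2)C(C)(C)C)[C@H](C[C@]2(C)COC(C)(C)O2)O1 | intermediate
17 | trimethylammonium iodide of 16 | O=C1[C@H](C[N+](C)(C)C)[C@@H](CO[Si](c2ccccc2)(c2ccccc2)C(C)(C)C)[C@H](C[C@]2(C)COC(C)(C)O2)O1.[I-] | intermediate
18 | (4S,5S)-4-{[tert-butyl(diphenyl)silyl]oxymethyl}-3-methylidene-5-{[(4R)-2,2,4-trimethyl-1,3-dioxolan-4-yl]methyl}oxolan-2-one | O=C1C(=C)[C@@H](CO[Si](c2ccccc2)(c2ccccc2)C(C)(C)C)[C@H](C[C@]2(C)COC(C)(C)O2)O1 | intermediate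
19 | (4S,5S)-4-{[tert-butyl(diphenyl)silyl]oxymethyl}-5-[(2R)-2,3-dihydroxy-2-methylpropyl]-3-methylideneoxolan-2-one | O=C1C(=C)[C@@H](CO[Si](c2ccccc2)(c2ccccc2)C(C)(C)C)[C@H](C[C@@](C)(O)CO)O1 | intermediate
20 | (2R)-3-[(2S,3S)-3-{[tert-butyl(diphenyl)silyl]oxymethyl}-4-methylidene-5-oxooxolan-2-yl]-2-hydroxy-2-methylpropanal | O=C1C(=C)[C@@H](CO[Si](c2ccccc2)(c2ccccc2)C(C)(C)C)[C@H](C[C@@](C)(O)C=O)O1 | intermediate
21 | C10 triethylsilyl ether of 20 | O=C1C(=C)[C@@H](CO[Si](c2ccccc2)(c2ccccc2)C(C)(C)C)[C@H](C[C@@](C)(O[Si](CC)(CC)CC)C=O)O1 | intermediate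
22 | but-3-yn-2-ol (racemic) | CC(O)C#C | starting material
23 | 3,4-dimethyl-1-oxa-2-magnesacyclopent-... alkenylmagnesium alkoxide (five-membered ring O–Mg–C5H=C4(Me)–CH(Me)) | CC1O[Mg]C=C1C | intermediate
24 | (Z)-4-iodo-3-methylbut-3-en-2-ol (racemic) | CC(O)/C(C)=C\I | intermediate
25 | (Z)-4-iodo-3-methylbut-3-en-2-one | CC(=O)/C(C)=C\I | intermediate
26 | O-dibutylboryl dienolate of 25 | C=C(OB(CCCC)CCCC)/C(C)=C\I | intermediate
27 | β-hydroxy ketone, chain C10(OTES)–C1H(OH)–C2H2–C3(=O)–C4(Me)=C5HI on lactone 21 (4Z,7S,8S,10R; C1 epimers) | O=C1C(=C)[C@@H](CO[Si](c2ccccc2)(c2ccccc2)C(C)(C)C)[C@H](C[C@@](C)(O[Si](CC)(CC)CC)C(O)CC(=O)/C(C)=C\I)O1 | intermediate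
28 | 1,3-diketone from 27 (4Z,7S,8S,10R) | O=C1C(=C)[C@@H](CO[Si](c2ccccc2)(c2ccccc2)C(C)(C)C)[C@H](C[C@@](C)(O[Si](CC)(CC)CC)C(=O)CC(=O)/C(C)=C\I)O1 | intermediate
29 | C10-hydroxy 1,3-diketone | O=C1C(=C)[C@@H](CO[Si](c2ccccc2)(c2ccccc2)C(C)(C)C)[C@H](C[C@@](C)(O)C(=O)CC(=O)/C(C)=C\I)O1 | intermediate
30 | 3(2H)-furanone with C6 TBDPS ether (4Z,7S,8S,10R) | O=C1C(=C)[C@@H](CO[Si](c2ccccc2)(c2ccccc2)C(C)(C)C)[C@H](C[C@@]2(C)OC(=CC2=O)/C(C)=C\I)O1 | intermediate
31 | furanone alcohol: trans α-methylene lactone with C7 CH2OH, whose C8 CH2 carries the 2-methyl-5-[(Z)-1-iodoprop-1-en-2-yl]-3(2H)-furanon-2-yl group (4Z,7S,8S,10R) | O=C1C(=C)[C@@H](CO)[C@H](C[C@@]2(C)OC(=CC2=O)/C(C)=C\I)O1 | intermediate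
32 | C6 aldehyde of 31 (4Z,7R,8S,10R), precursor of the ring closure | O=C[C@@H]1C(=C)C(=O)O[C@H]1C[C@@]2(C)OC(=CC2=O)/C(C)=C\I | intermediate
33 | (Z)-C5-alkenylchromium(III) dichloride derived from 32 | O=C[C@@H]1C(=C)C(=O)O[C@H]1C[C@@]2(C)OC(=CC2=O)/C(C)=C\[Cr](Cl)Cl | intermediate
34 | C6-hydroxy macrocycle (4Z,6R,7S,8S,10R), the target without its ester | C=C1C(=O)O[C@H]2C[C@@]3(C)OC(=CC3=O)/C(C)=C\[C@@H](O)[C@H]12 | intermediate
35 | (R)-2-methylglycidol [(2R)-2-methyloxiran-2-yl]methanol | OC[C@]1(C)CO1 | starting material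
36 | (S)-2-methyloxirane-2-carboxylic acid | OC(=O)[C@]1(C)CO1 | intermediate
37 | (S)-2-methyloxirane-2-carboxylic 2,4,6-trichlorobenzoic anhydride | O=C(OC(=O)[C@]1(C)CO1)c1c(Cl)cc(Cl)cc1Cl | intermediate
38 | CNP0321429.1 (4Z,6R,7R,8S,10R,2'S) | C=C1C(=O)O[C@H]2C[C@@]3(C)OC(=CC3=O)/C(C)=C\[C@@H](OC(=O)[C@]3(C)CO3)[C@H]12 | target

**Totals**
Total step count: 21.
Longest linear sequence: 17 steps (steps 1–3, 5–12, 15–19 and 21, from 1 to 38).

**Steps most likely to fail**

Step 19. The ring constraint may override the Felkin–Anh rotamer, so that C5 adds to the Si face of the formyl group (poor or reversed facial selectivity at C6). The fallback sets out from 32. The same closure is accepted as a route to the 6S alcohol, the 6-epi-macrocyclic alcohol F1, and the centre is corrected in the acylation itself. Mitsunobu esterification of F1 with acid 36 (PPh3, DIAD, PhMe, 0 °C) displaces the activated allylic oxygen with inversion and comes back to the route at 38. Control by facial selectivity is thus replaced by control through SN2 inversion.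

Step 18. Enolisation at C7 during oxidation, filtration or the slow addition may move the C11=C13 double bond into conjugation with the formyl group, or epimerise C7. In the fallback the acrylate is masked before C6 is oxidised.
- Setting out from 31, thiophenol with catalytic Et3N (CH2Cl2, 0 °C) should add to C13 of the unhindered exocyclic acrylate faster than to the trisubstituted iodo-dienone. This gives the 13-phenylthio-11,13-dihydro alcohol F2.
- Dess–Martin oxidation gives the saturated formyl lactone F3, in which C7–H is no longer allylic and the all-trans lactone is the thermodynamic isomer.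
- Ni/Cr closure gives the sulfide macrocycle F4, and Yamaguchi acylation with 36 gives the sulfide ester F5.
- mCPBA (1 equiv, −78 °C) gives the sulfoxide F6. Thermal syn elimination (PhMe, CaCO3, 100 °C) restores C11=C13 and comes back at 38.

Step 17. Before the furanone has formed, the enol oxygen of the diketone may attack C5 in a 6-endo addition–elimination with loss of iodide (γ-pyranone formation), or the acid may isomerise the Z-iodoalkene. The fallback avoids any 1,3-diketone by going through a γ-hydroxy ynone.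
- Commercial propargyl alcohol is taken by the same copper-catalysed methylmagnesiation–iodination to (Z)-3-iodo-2-methylprop-2-en-1-ol F7.
- MnO2 oxidation gives (Z)-3-iodo-2-methylprop-2-enal F8, and the Ohira–Bestmann reagent (K2CO3, MeOH, 0 °C) gives (Z)-1-iodo-2-methylbut-1-en-3-yne F9.
- Setting out from 21, the lithium acetylide of F9 (LiHMDS, THF, −78 °C) adds to the aldehyde to give the propargylic alcohol F10. Dess–Martin oxidation gives the ynone F11.
- HF·pyridine removes both silyl groups to give the hydroxy ynone F12. A cationic gold(I) catalyst (Ph3PAuCl, AgOTf, PhMe, rt) then closes the furanone by 5-endo-dig attack of the C10 hydroxyl on C3, which comes back to the route at 31.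

**Further compounds**
F1 | step 19 | 6-epi-macrocyclic alcohol (4Z,6S,7S,8S,10R) | C=C1C(=O)O[C@H]2C[C@@]3(C)OC(=CC3=O)/C(C)=C\[C@H](O)[C@H]12
F2 | step 18 | 13-phenylthio-11,13-dihydro alcohol (C13 trans to C6) | O=C1[C@H](CSc2ccccc2)[C@@H](CO)[C@H](C[C@@]2(C)OC(=CC2=O)/C(C)=C\I)O1
F3 | step 18 | saturated formyl lactone (13-phenylthio) | O=C1[C@H](CSc2ccccc2)[C@@H](C=O)[C@H](C[C@@]2(C)OC(=CC2=O)/C(C)=C\I)O1
F4 | step 18 | sulfide macrocycle (6R alcohol, 13-phenylthio) | O=C1O[C@H]2C[C@@]3(C)OC(=CC3=O)/C(C)=C\[C@@H](O)[C@@H]2[C@H]1CSc1ccccc1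
F5 | step 18 | sulfide ester (13-phenylthio-11,13-dihydro target) | O=C1O[C@H]2C[C@@]3(C)OC(=CC3=O)/C(C)=C\[C@@H](OC(=O)[C@]3(C)CO3)[C@@H]2[C@H]1CSc1ccccc1
F6 | step 18 | sulfoxide of F5 (sulfur epimers) | O=C1O[C@H]2C[C@@]3(C)OC(=CC3=O)/C(C)=C\[C@@H](OC(=O)[C@]3(C)CO3)[C@@H]2[C@H]1CS(=O)c1ccccc1
F7 | step 17 | (Z)-3-iodo-2-methylprop-2-en-1-ol | OC/C(C)=C\I
F8 | step 17 | (Z)-3-iodo-2-methylprop-2-enal | O=C/C(C)=C\I
F9 | step 17 | (Z)-1-iodo-2-methylbut-1-en-3-yne | C#C/C(C)=C\I
F10 | step 17 | propargylic alcohol (C1 epimers) | O=C1C(=C)[C@@H](CO[Si](c2ccccc2)(c2ccccc2)C(C)(C)C)[C@H](C[C@@](C)(O[Si](CC)(CC)CC)C(O)C#C/C(C)=C\I)O1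
F11 | step 17 | ynone | O=C1C(=C)[C@@H](CO[Si](c2ccccc2)(c2ccccc2)C(C)(C)C)[C@H](C[C@@](C)(O[Si](CC)(CC)CC)C(=O)C#C/C(C)=C\I)O1
F12 | step 17 | hydroxy ynone (C6 and C10 hydroxyls free) | O=C1C(=C)[C@@H](CO)[C@H](C[C@@](C)(O)C(=O)C#C/C(C)=C\I)O1
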